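**Plan**

- Retrosynthetic cuts, in order: the O1–C5 bond of the oxolane (O1, C2H2, C3 carrying OH and the arylmethyl group, C4 carrying CH2OH, C5 carrying the aryl group), which leaves an open-chain hexol; then, with C2 and the C4 hydroxymethyl carbon raised to the acid level (a γ-lactone acid), the C3–O and C3–CH2Ar bonds; last the C4–C5 bond (aldol).
- Forward: succinyl imide plus O-benzylvanillin (aldol, which closes a temporary γ-lactone ring), arylmethylation, hydroxylation, LiAlH4 opening of the lactone, debenzylation, and closure of the oxolane ring as the last step.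
- Stereochemistry: C4 comes from a bought oxazolidinone auxiliary (Evans aldol). C3 is relayed from C4 on the lactone template, where oxygen enters anti to the carboxylate from either C3 epimer. C5 is relayed from C4 in the ring closure, which is stereoconvergent because C5 becomes planar.
- Enabling feature: the 4-hydroxy-3-methoxyphenyl ring on C5, whose free para hydroxyl lets C5 ionise to a p-quinone methide, together with the C2 hydroxyl placed 1,4 to C5, the only hydroxyl that can close a five-membered ring.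

Key step: step 9

Remark: the target is taken as (−)-olivil, (3S,4R,5S); "C2 to C5" without further words means the oxolane numbering of the target, and the lactone intermediates carry their own ring numbering where this is stated.

**Route**

Step 1
Reactants: 1 (S)-4-benzyl-1,3-oxazolidin-2-one; 2 methyl 4-chloro-4-oxobutanoate
Product: 3 methyl 4-[(4S)-4-benzyl-2-oxo-1,3-oxazolidin-3-yl]-4-oxobutanoate
Conditions: n-BuLi, THF, −78 °C; then 2, −78 to 0 °C
Reagents that add atoms: none
Why: N-acylation of the lithiated oxazolidinone by an acid chloride is the standard entry to N-acyl oxazolidinones, and the methyl ester should not be touched at low temperature.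

Step 2
Reactants: 3 methyl 4-[(4S)-4-benzyl-2-oxo-1,3-oxazolidin-3-yl]-4-oxobutanoate; 4 4-(benzyloxy)-3-methoxybenzaldehyde
Product: 6 (4S)-4-benzyl-3-{[(2S,3S)-2-[4-(benzyloxy)-3-methoxyphenyl]-5-oxooxolan-3-yl]carbonyl}-1,3-oxazolidin-2-one, via syn-aldol adduct 5 (not isolated)
Conditions: Bu2BOTf, i-Pr2NEt, CH2Cl2, 0 °C; 4, −78 to 0 °C; pH 7 buffer, MeOH, H2O2, 0 °C; then PPTS (cat.), CH2Cl2, rt
Reagents that add atoms: none
Why: Evans syn-aldol reaction, in which soft enolisation takes place only on the imide side and the Z boron enolate adds to the aldehyde through a chair Zimmerman–Traxler transition state on the face away from the benzyl group of the auxiliary, which sets lactone C3 (the later C4) as S and lactone C2 as S, after which the γ-hydroxy ester 5 should close to the trans γ-lactone with loss of methanol.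

Step 3
Reactants: 6 (4S)-4-benzyl-3-{[(2S,3S)-2-[4-(benzyloxy)-3-methoxyphenyl]-5-oxooxolan-3-yl]carbonyl}-1,3-oxazolidin-2-one
Product: 8 (2S,3S)-2-[4-(benzyloxy)-3-methoxyphenyl]-5-oxooxolane-3-carboxylic acid, via peroxy acid 7 (not isolated)
Conditions: LiOH, H2O2, THF–H2O, 0 °C; Na2SO3 (aq); HCl (aq) to pH 2
Reagents that add atoms: hydrogen peroxide (OO)
Why: Hydroperoxide cleavage of an N-acyl oxazolidinone, in which lithium hydroperoxide attacks the exocyclic imide carbonyl selectively, sulfite reduces the peroxy acid, and acidification recloses any lactone that was opened, without enolisation of the stereocentres.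

Step 4
Reactants: 9 [4-(benzyloxy)-3-methoxyphenyl]methanol
Product: 10 1-(benzyloxy)-4-(bromomethyl)-2-methoxybenzene
Conditions: PBr3, Et2O, 0 °C
Reagents that add atoms: phosphorus tribromide (BrP(Br)Br)
Why: Conversion of a primary benzylic alcohol to the bromide by SN2 displacement of its phosphite ester, under which the aryl benzyl ether is stable.

Step 5
Reactants: 8 (2S,3S)-2-[4-(benzyloxy)-3-methoxyphenyl]-5-oxooxolane-3-carboxylic acid; 10 1-(benzyloxy)-4-(bromomethyl)-2-methoxybenzene
Product: 11 (2S,3S,4S)-4-[4-(benzyloxy)-3-methoxybenzyl]-2-[4-(benzyloxy)-3-methoxyphenyl]-5-oxooxolane-3-carboxylic acid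
Conditions: NaN(SiMe3)2 (2.2 equiv), THF, −78 °C; then 10, −78 to −40 °C; HCl (aq)
Reagents that add atoms: none
Why: Enolate alkylation of the carboxylate/lactone-enolate dianion, in which the carboxylate keeps lactone C3 from being deprotonated (and so from β-elimination) and the bromide should enter lactone C4 anti to the carboxylate; the C4 configuration is of no consequence because step 6 erases it.

Step 6
Reactants: 11 (2S,3S,4S)-4-[4-(benzyloxy)-3-methoxybenzyl]-2-[4-(benzyloxy)-3-methoxyphenyl]-5-oxooxolane-3-carboxylic acid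
Product: 12 (2S,3R,4S)-4-[4-(benzyloxy)-3-methoxybenzyl]-2-[4-(benzyloxy)-3-methoxyphenyl]-4-hydroxy-5-oxooxolane-3-carboxylic acid
Conditions: KN(SiMe3)2 (2.5 equiv), THF, −78 to −40 °C; then 2-(phenylsulfonyl)-3-phenyloxaziridine, −78 °C; HCl (aq)
Reagents that add atoms: 2-(phenylsulfonyl)-3-phenyloxaziridine (O=S(=O)(c1ccccc1)N1OC1c1ccccc1)
Why: Electrophilic α-hydroxylation of a lactone enolate by an N-sulfonyloxaziridine, in which the planar enolate at lactone C4 should take up oxygen on the face anti to the neighbouring C3 carboxylate, so that the hydroxyl ends trans and the arylmethyl group cis to the carboxyl (the later C3 of the target, S) from either C4 epimer of 11.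

Step 7
Reactants: 12 (2S,3R,4S)-4-[4-(benzyloxy)-3-methoxybenzyl]-2-[4-(benzyloxy)-3-methoxyphenyl]-4-hydroxy-5-oxooxolane-3-carboxylic acid
Product: 13 (2S,3R)-2-[4-(benzyloxy)-3-methoxybenzyl]-3-{(S)-[4-(benzyloxy)-3-methoxyphenyl](hydroxy)methyl}butane-1,2,4-triol
Conditions: LiAlH4, THF, 0 °C to reflux; NaOH (aq) work-up
Reagents that add atoms: none
Why: Hydride reduction should take the lactone to the 1,4-diol and the carboxylic acid to the primary alcohol without touching the stereocentres or the benzyl ethers.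

Step 8
Reactants: 13 (2S,3R)-2-[4-(benzyloxy)-3-methoxybenzyl]-3-{(S)-[4-(benzyloxy)-3-methoxyphenyl](hydroxy)methyl}butane-1,2,4-triol
Product: 14 (2S,3R)-2-(4-hydroxy-3-methoxybenzyl)-3-[(S)-hydroxy(4-hydroxy-3-methoxyphenyl)methyl]butane-1,2,4-triol
Conditions: H2 (1 atm), Pd/C (10 wt %), EtOAc–MeOH, rt
Reagents that add atoms: none
Why: Hydrogenolysis of aryl benzyl ethers is much faster in neutral medium than that of a secondary benzylic alcohol, so both phenols should be set free with all four carbinols intact.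

Step 9
Reactants: 14 (2S,3R)-2-(4-hydroxy-3-methoxybenzyl)-3-[(S)-hydroxy(4-hydroxy-3-methoxyphenyl)methyl]butane-1,2,4-triol
Product: 16 (3S,4R,5S)-5-(4-hydroxy-3-methoxyphenyl)-3-(4-hydroxy-3-methoxybenzyl)-4-(hydroxymethyl)oxolan-3-ol [(−)-olivil], via p-quinone methide 15 (not isolated)
Conditions: (±)-camphor-10-sulfonic acid (0.1 equiv), MeCN–THF, 0.01 M, 0 °C to rt; NaHCO3 quench at full conversion
Reagents that add atoms: none
Why: Protonation of the C5 carbinol and loss of water, pushed by the free para hydroxyl of the aryl ring, should give the p-quinone methide 15 (in its O-protonated form), which is planar at C5 so that either C5 epimer of 14 would converge on it, and the C2 primary hydroxyl then adds to the methide carbon in an intramolecular oxa-1,6-addition that restores the arene. The closest known reaction type is the acid-mediated cyclodehydration of 1-arylbutane-1,4-diols to 2-aryl oxolanes through benzylic cations or quinone methides, as used for furan-type lignans. The oxolane ring closes in the 5-exo-trig mode onto the exocyclic C=C of 15. The new stereocentre C5 is controlled by C4: the aryl group should take the side trans to the C4 hydroxymethyl group to avoid eclipsing in the envelope transition state, and because the closure is reversible under the conditions the 4,5-trans ring is also the thermodynamic outcome. The step needs selectivity among four hydroxyls and against C-attack: only the C2 hydroxyl reaches C5 through a five-membered ring (the C3 hydroxyl and the C4 hydroxymethyl would give oxetanes), and Friedel–Crafts closure by the second aryl ring to a six-membered aryltetralin is slower and is held back by catalytic acid, dilution, low temperature and an early quench.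

**Compound list**

1 | (S)-4-benzyl-1,3-oxazolidin-2-one | O=C1N[C@@H](Cc2ccccc2)CO1 | starting material
2 | methyl 4-chloro-4-oxobutanoate | COC(=O)CCC(Cl)=O | starting material
3 | methyl 4-[(4S)-4-benzyl-2-oxo-1,3-oxazolidin-3-yl]-4-oxobutanoate | COC(=O)CCC(=O)N1[C@@H](Cc2ccccc2)COC1=O | intermediate
4 | 4-(benzyloxy)-3-methoxybenzaldehyde | COc1cc(C=O)ccc1OCc1ccccc1 | starting material
5 | methyl (3S)-3-{(S)-[4-(benzyloxy)-3-methoxyphenyl](hydroxy)methyl}-4-[(4S)-4-benzyl-2-oxo-1,3-oxazolidin-3-yl]-4-oxobutanoate (syn-aldol adduct, not isolated) | COC(=O)C[C@@H]([C@H](O)c1ccc(OCc2ccccc2)c(OC)c1)C(=O)N1[C@@H](Cc2ccccc2)COC1=O | intermediate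
6 | (4S)-4-benzyl-3-{[(2S,3S)-2-[4-(benzyloxy)-3-methoxyphenyl]-5-oxooxolan-3-yl]carbonyl}-1,3-oxazolidin-2-one | O=C1O[C@H](c2ccc(OCc3ccccc3)c(OC)c2)[C@@H](C(=O)N2[C@@H](Cc3ccccc3)COC2=O)C1 | intermediate
7 | (2S,3S)-2-[4-(benzyloxy)-3-methoxyphenyl]-5-oxooxolane-3-carboperoxoic acid (not isolated) | O=C1O[C@H](c2ccc(OCc3ccccc3)c(OC)c2)[C@@H](C(=O)OO)C1 | intermediate
8 | (2S,3S)-2-[4-(benzyloxy)-3-methoxyphenyl]-5-oxooxolane-3-carboxylic acid | O=C1O[C@H](c2ccc(OCc3ccccc3)c(OC)c2)[C@@H](C(=O)O)C1 | intermediate
9 | [4-(benzyloxy)-3-methoxyphenyl]methanol | COc1cc(CO)ccc1OCc1ccccc1 | starting material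
10 | 1-(benzyloxy)-4-(bromomethyl)-2-methoxybenzene | COc1cc(CBr)ccc1OCc1ccccc1 | intermediate
11 | (2S,3S,4S)-4-[4-(benzyloxy)-3-methoxybenzyl]-2-[4-(benzyloxy)-3-methoxyphenyl]-5-oxooxolane-3-carboxylic acid | O=C1O[C@H](c2ccc(OCc3ccccc3)c(OC)c2)[C@@H](C(=O)O)[C@@H]1Cc1ccc(OCc2ccccc2)c(OC)c1 | intermediate
12 | (2S,3R,4S)-4-[4-(benzyloxy)-3-methoxybenzyl]-2-[4-(benzyloxy)-3-methoxyphenyl]-4-hydroxy-5-oxooxolane-3-carboxylic acid | O=C1O[C@H](c2ccc(OCc3ccccc3)c(OC)c2)[C@@H](C(=O)O)[C@@]1(O)Cc1ccc(OCc2ccccc2)c(OC)c1 | intermediate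
13 | (2S,3R)-2-[4-(benzyloxy)-3-methoxybenzyl]-3-{(S)-[4-(benzyloxy)-3-methoxyphenyl](hydroxy)methyl}butane-1,2,4-triol | COc1cc(C[C@@](O)(CO)[C@H](CO)[C@H](O)c2ccc(OCc3ccccc3)c(OC)c2)ccc1OCc1ccccc1 | intermediate
14 | (2S,3R)-2-(4-hydroxy-3-methoxybenzyl)-3-[(S)-hydroxy(4-hydroxy-3-methoxyphenyl)methyl]butane-1,2,4-triol | COc1cc(C[C@@](O)(CO)[C@H](CO)[C@H](O)c2ccc(O)c(OC)c2)ccc1O | intermediate
15 | p-quinone methide of 14: 4-alkylidene-2-methoxycyclohexa-2,5-dien-1-one, planar at the former carbinol carbon, other two stereocentres unchanged (not isolated) | COC1=CC(=C[C@@H](CO)[C@](O)(CO)Cc2ccc(O)c(OC)c2)C=CC1=O | intermediate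
16 | (3S,4R,5S)-5-(4-hydroxy-3-methoxyphenyl)-3-(4-hydroxy-3-methoxybenzyl)-4-(hydroxymethyl)oxolan-3-ol, (−)-olivil | COc1cc(C[C@@]2(O)CO[C@H](c3ccc(O)c(OC)c3)[C@H]2CO)ccc1O | target

**Count and risks**

Total step count: 9. Longest linear sequence: 8 steps (steps 1, 2, 3, 5, 6, 7, 8, 9); step 4 is a one-step side branch.

Steps most likely to fail:

Step 6. What may go wrong: incomplete enolisation of the hindered carbon next to the carboxylate in the doubly charged substrate, or oxygen transfer to the wrong face. Fallback: setting out from 11, the acid alone would be reduced with BH3·SMe2 (THF, 0 °C) to the hydroxymethyl lactone F1, which would be silylated at once (TBSCl, imidazole, DMF) to the silyl ether F2. The neutral lactone enolate of F2 (KN(SiMe3)2, THF, −78 °C; same oxaziridine) should be hydroxylated anti to the silyloxymethyl group to give the α-hydroxy lactone F3. LiAlH4 would then give the mono-silylated tetrol F4, and Bu4NF in THF would bring the route back at 13.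

Step 9. What may go wrong: capture of the quinone methide by the second arene (Friedel–Crafts closure to the aryltetralin), fragmentation of the benzylic cation, or re-ionisation of the product on long exposure to acid. Fallback without any benzylic ionisation: setting out from 12, BH3·SMe2 would reduce the acid to the hydroxymethyl hydroxy lactone F5, used at once, and i-Bu2AlH (CH2Cl2, −78 °C) would give the lactol F6. Et3SiH with BF3·OEt2 (CH2Cl2, −78 °C) should deoxygenate F6 through the cyclic oxocarbenium ion to the bis-benzyl ether of the target F7; here the ring is never opened and C5 keeps the S configuration from the aldol step. Hydrogenolysis (H2, Pd/C, EtOAc) would come back to the route at 16.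

Step 5. What may go wrong: O-alkylation of the carboxylate, proton exchange leading to double alkylation, or ring opening by β-elimination. Fallback: setting out from 8, the same dianion (NaN(SiMe3)2, THF, −78 °C) would be added to aldehyde 4 in an aldol reaction to give the β-hydroxy adduct F8. Acid-catalysed dehydration (p-TsOH, PhMe, 60 °C) should give the E-arylidene lactone F9, and conjugate reduction (NaBH4, NiCl2·6H2O, MeOH, 0 °C) would come back at 11, either C4 epimer of which serves in step 6.

**Further compounds**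

F1 | step 6 | (3S,4R,5S)-3-[4-(benzyloxy)-3-methoxybenzyl]-5-[4-(benzyloxy)-3-methoxyphenyl]-4-(hydroxymethyl)oxolan-2-one | O=C1O[C@H](c2ccc(OCc3ccccc3)c(OC)c2)[C@@H](CO)[C@@H]1Cc1ccc(OCc2ccccc2)c(OC)c1
F2 | step 6 | tert-butyldimethylsilyl ether of F1 at the hydroxymethyl group | O=C1O[C@H](c2ccc(OCc3ccccc3)c(OC)c2)[C@@H](CO[Si](C)(C)C(C)(C)C)[C@@H]1Cc1ccc(OCc2ccccc2)c(OC)c1
F3 | step 6 | α-hydroxy lactone from F2, hydroxyl trans to the silyloxymethyl group | O=C1O[C@H](c2ccc(OCc3ccccc3)c(OC)c2)[C@@H](CO[Si](C)(C)C(C)(C)C)[C@@]1(O)Cc1ccc(OCc2ccccc2)c(OC)c1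
F4 | step 6 | mono-silyl ether of 13 (silyl on the hydroxymethyl group of the CH carbon) | COc1cc(C[C@@](O)(CO)[C@H](CO[Si](C)(C)C(C)(C)C)[C@H](O)c2ccc(OCc3ccccc3)c(OC)c2)ccc1OCc1ccccc1
F5 | step 9 | (3S,4R,5S)-3-[4-(benzyloxy)-3-methoxybenzyl]-5-[4-(benzyloxy)-3-methoxyphenyl]-3-hydroxy-4-(hydroxymethyl)oxolan-2-one | O=C1O[C@H](c2ccc(OCc3ccccc3)c(OC)c2)[C@@H](CO)[C@@]1(O)Cc1ccc(OCc2ccccc2)c(OC)c1
F6 | step 9 | lactol of F5 (oxolane-2,3-diol, both anomers) | OC1O[C@H](c2ccc(OCc3ccccc3)c(OC)c2)[C@@H](CO)[C@@]1(O)Cc1ccc(OCc2ccccc2)c(OC)c1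
F7 | step 9 | (3S,4R,5S)-3-[4-(benzyloxy)-3-methoxybenzyl]-5-[4-(benzyloxy)-3-methoxyphenyl]-4-(hydroxymethyl)oxolan-3-ol | COc1cc(C[C@@]2(O)CO[C@H](c3ccc(OCc4ccccc4)c(OC)c3)[C@H]2CO)ccc1OCc1ccccc1
F8 | step 5 | aldol adduct of 8 with 4 at lactone C4 (carbinol configuration not defined) | O=C1O[C@H](c2ccc(OCc3ccccc3)c(OC)c2)[C@@H](C(=O)O)[C@@H]1C(O)c1ccc(OCc2ccccc2)c(OC)c1
F9 | step 5 | (2S,3S,E)-4-[4-(benzyloxy)-3-methoxybenzylidene]-2-[4-(benzyloxy)-3-methoxyphenyl]-5-oxooxolane-3-carboxylic acid | O=C1O[C@H](c2ccc(OCc3ccccc3)c(OC)c2)[C@@H](C(=O)O)/C1=C\c1ccc(OCc2ccccc2)c(OC)c1
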